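**Retrosynthetic overview**
- The strategy rests on ring B, the hydroxylated benzene ring of the depsidone. Its free C–OH and its lactone C–O are para; between them sit, on one side, the two carbons that carry the pyran (the O-bearing carbon next to C–OH, the C-bearing carbon next to the lactone C–O) and, on the other, the aryloxy carbon and one CH.
- This pattern is cut into a carbene carbon (C–OMe, later C–OH), the two alkene carbons of a dihydropyran, one CO (the lactone C–O carbon) and the two carbons of a terminal alkyne (Dötz benzannulation). The diaryl ether oxygen comes in on the alkyne, as the ethynyl ether of the ring A salicylate.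
- After the benzannulation: methoxyphenol to quinone to hydroquinone, ester cleavage, closure of the seven-membered lactone, then loss of the C4 silyloxy group (ring B chromene C=C) and of the MOM group.
- Ring A alkyne from methyl 2,4,6-trihydroxybenzoate: C-prenylation, chromene by propargyl ether Claisen rearrangement, site-selective protection, O-alkynylation. Carbene complex from 2,2-dimethyl-2,3-dihydro-4H-pyran-4-one.
- Ring order: ring A pyran, then ring B benzene (its pyran is already present, saturated), then the lactone ring, then the ring B pyran C=C.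

Key step: step 12

Remark on the chemistry: the silyloxy-bearing carbon of the pyran fragment is carried as a racemate; it becomes sp2 in the last step and the target has no stereocentre.

**Route**

Step 1
Reactants: 1 2,2-dimethyl-2,3-dihydro-4H-pyran-4-one
Product: 2 (±)-2,2-dimethyl-3,4-dihydro-2H-pyran-4-ol
Conditions: NaBH4, CeCl3·7H2O, MeOH, −40 → 0 °C
Reagents that add atoms: none
Why: Luche 1,2-reduction of the vinylogous ester carbonyl should give the allylic alcohol without touching the enol ether; the new centre is racemic.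

Step 2
Reactants: 2 (±)-2,2-dimethyl-3,4-dihydro-2H-pyran-4-ol
Product: 3 (±)-tert-butyl[(2,2-dimethyl-3,4-dihydro-2H-pyran-4-yl)oxy]dimethylsilane
Conditions: TBSCl, imidazole, DMF, rt
Reagents that add atoms: tert-butyldimethylsilyl chloride, CC(C)(C)[Si](C)(C)Cl
Why: Standard silylation of a secondary alcohol under non-acidic conditions that spare the enol ether.

Step 3
Reactants: 3 (±)-tert-butyl[(2,2-dimethyl-3,4-dihydro-2H-pyran-4-yl)oxy]dimethylsilane; 4 chromium hexacarbonyl Cr(CO)6
Product: 7 (±)-pentacarbonyl{methoxy[4-(tert-butyldimethylsilyloxy)-2,2-dimethyl-3,4-dihydro-2H-pyran-6-yl]carbene}chromium, via 6-lithiodihydropyran 5 (not isolated), via lithium acylchromate 6 (not isolated)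
Conditions: t-BuLi, THF, −78 → 0 °C; Cr(CO)6, THF, 0 °C → rt; then Me3OBF4, CH2Cl2, 0 °C
Reagents that add atoms: trimethyloxonium tetrafluoroborate, C[O+](C)C.F[B-](F)(F)F
Why: Fischer carbene synthesis: the vinylic CH next to the ring oxygen is lithiated (as with silylated glycals), the vinyllithium adds to a CO ligand, and the acylchromate is O-methylated.

Step 4
Reactants: 8 methyl 2,4,6-trihydroxybenzoate
Product: 9 methyl 2,4,6-trihydroxy-3-(3-methylbut-2-en-1-yl)benzoate
Conditions: prenyl bromide (1.0 equiv), DBU, THF, 0 °C → rt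
Reagents that add atoms: prenyl bromide (1-bromo-3-methylbut-2-ene), CC(C)=CCBr
Why: C-alkylation of a phloroglucinol-type phenoxide by an allylic bromide; C3 and C5 are equivalent, so regiochemistry is fixed and only over-alkylation and O-alkylation must be held back by stoichiometry.

Step 5
Reactants: 9 methyl 2,4,6-trihydroxy-3-(3-methylbut-2-en-1-yl)benzoate
Product: 10 methyl 2,6-dihydroxy-3-(3-methylbut-2-en-1-yl)-4-[(2-methylbut-3-yn-2-yl)oxy]benzoate
Conditions: 3-chloro-3-methylbut-1-yne, DBU, CuCl2·2H2O (cat.), MeCN, 0 °C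
Reagents that add atoms: 3-chloro-3-methylbut-1-yne, CC(C)(Cl)C#C
Why: Copper-catalysed propargylic etherification picks the para hydroxyl, the most acidic and the only one not hydrogen-bonded to the ester.

Step 6
Reactants: 10 methyl 2,6-dihydroxy-3-(3-methylbut-2-en-1-yl)-4-[(2-methylbut-3-yn-2-yl)oxy]benzoate
Product: 11 methyl 6-(tert-butyldimethylsilyloxy)-2-hydroxy-3-(3-methylbut-2-en-1-yl)-4-[(2-methylbut-3-yn-2-yl)oxy]benzoate
Conditions: TBSCl (1.05 equiv), imidazole, DMF, 0 °C
Reagents that add atoms: tert-butyldimethylsilyl chloride, CC(C)(C)[Si](C)(C)Cl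
Why: Sterically controlled silylation: the hydroxyl flanked by CH should react, the one buttressed by the prenyl group and chelated to the ester should not.

Step 7
Reactants: 11 methyl 6-(tert-butyldimethylsilyloxy)-2-hydroxy-3-(3-methylbut-2-en-1-yl)-4-[(2-methylbut-3-yn-2-yl)oxy]benzoate
Product: 12 methyl 6-(tert-butyldimethylsilyloxy)-2-(methoxymethoxy)-3-(3-methylbut-2-en-1-yl)-4-[(2-methylbut-3-yn-2-yl)oxy]benzoate
Conditions: NaH, MOMCl, THF, 0 °C
Reagents that add atoms: chloromethyl methyl ether, COCCl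
Why: Williamson-type alkylation of the one remaining, chelated phenoxide; brief exposure at 0 °C keeps the aryl silyl ether in place.

Step 8
Reactants: 12 methyl 6-(tert-butyldimethylsilyloxy)-2-(methoxymethoxy)-3-(3-methylbut-2-en-1-yl)-4-[(2-methylbut-3-yn-2-yl)oxy]benzoate
Product: 13 methyl 5-(tert-butyldimethylsilyloxy)-7-(methoxymethoxy)-2,2-dimethyl-8-(3-methylbut-2-en-1-yl)-2H-chromene-6-carboxylate
Conditions: xylenes, 140 °C
Reagents that add atoms: none
Why: Aryl propargyl ether Claisen rearrangement to the only free ortho carbon (the other carries the prenyl group), then enolisation, 1,5-hydrogen shift and oxa-6π electrocyclisation, should close the 2,2-dimethyl-2H-chromene.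

Step 9
Reactants: 13 methyl 5-(tert-butyldimethylsilyloxy)-7-(methoxymethoxy)-2,2-dimethyl-8-(3-methylbut-2-en-1-yl)-2H-chromene-6-carboxylate
Product: 14 methyl 5-hydroxy-7-(methoxymethoxy)-2,2-dimethyl-8-(3-methylbut-2-en-1-yl)-2H-chromene-6-carboxylate
Conditions: TBAF, AcOH, THF, 0 °C
Reagents that add atoms: none
Why: Fluoride cleaves the aryl silyl ether and bares the single phenol, the one peri to the chromene CH, that is to carry the alkyne.

Step 10
Reactants: 14 methyl 5-hydroxy-7-(methoxymethoxy)-2,2-dimethyl-8-(3-methylbut-2-en-1-yl)-2H-chromene-6-carboxylate; 15 (bromoethynyl)triisopropylsilane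
Product: 16 methyl 7-(methoxymethoxy)-2,2-dimethyl-8-(3-methylbut-2-en-1-yl)-5-{[(triisopropylsilyl)ethynyl]oxy}-2H-chromene-6-carboxylate
Conditions: CuI (20 mol %), 1,10-phenanthroline, K3PO4, toluene, 90 °C
Reagents that add atoms: none
Why: Ullmann-type copper-catalysed C(sp)–O coupling of a phenol with a 1-bromoalkyne, the oxygen counterpart of the copper-catalysed ynamide coupling (copper-mediated alkynylation of phenols is established with 1,1-dibromoalkenes as alkyne source); 14 has one free hydroxyl and the bulky silyl cap holds back alkyne homocoupling.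

Step 11
Reactants: 16 methyl 7-(methoxymethoxy)-2,2-dimethyl-8-(3-methylbut-2-en-1-yl)-5-{[(triisopropylsilyl)ethynyl]oxy}-2H-chromene-6-carboxylate
Product: 17 methyl 5-(ethynyloxy)-7-(methoxymethoxy)-2,2-dimethyl-8-(3-methylbut-2-en-1-yl)-2H-chromene-6-carboxylate
Conditions: TBAF, THF, −40 → 0 °C; used at once
Reagents that add atoms: none
Why: Fluoride-induced protodesilylation of the alkynylsilane under non-acidic conditions, which the acid-sensitive terminal ynol ether needs.

Step 12
Reactants: 7 (±)-pentacarbonyl{methoxy[4-(tert-butyldimethylsilyloxy)-2,2-dimethyl-3,4-dihydro-2H-pyran-6-yl]carbene}chromium; 17 methyl 5-(ethynyloxy)-7-(methoxymethoxy)-2,2-dimethyl-8-(3-methylbut-2-en-1-yl)-2H-chromene-6-carboxylate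
Product: 19 (±)-methyl 5-{[4-(tert-butyldimethylsilyloxy)-5-hydroxy-8-methoxy-2,2-dimethylchroman-6-yl]oxy}-7-(methoxymethoxy)-2,2-dimethyl-8-(3-methylbut-2-en-1-yl)-2H-chromene-6-carboxylate, via tricarbonylchromium phenol complex 18 (not isolated)
Conditions: 17 (1.3 equiv), THF (0.05 M), 55 °C, Ar; then air, rt
Reagents that add atoms: none
Why: Dötz benzannulation: the ynol ether joins its CH terminus to the carbene carbon of 7 (after CO loss, or by direct attack of the electron-rich alkyne followed by CO loss), the resulting aryloxy-substituted dienylcarbene inserts CO to a chromium-bound dienylketene, and this closes onto C5 of the dihydropyran and tautomerises to the phenol, so that three C–C bonds form; air then strips Cr(CO)3 from complex 18. The closest known reactions are the benzannulation of alkenyl(methoxy)carbene chromium complexes, among them those made from 2-lithiated dihydropyrans, with terminal alkynes, and the thermal cyclisation of dienyl(alkoxy)carbene complexes to ortho-alkoxyphenols; aryloxyalkynes have been tried only rarely. Ring B is closed as a carbocycle by 6π electrocyclisation of the dienylketene, the new bond running from the CO-derived carbon to the pyran CH carbon. No stereocentre forms; C4 stays racemic. The step needs a single alkyne orientation, aryloxy carbon beside the CO-derived C–OH and CH beside C–OMe, and both the steric rule for terminal alkynes and the donor oxygen, which makes the CH terminus the nucleophilic end and stabilises the carbene carbon formed at the other, work in that direction.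

Step 13
Reactants: 19 (±)-methyl 5-{[4-(tert-butyldimethylsilyloxy)-5-hydroxy-8-methoxy-2,2-dimethylchroman-6-yl]oxy}-7-(methoxymethoxy)-2,2-dimethyl-8-(3-methylbut-2-en-1-yl)-2H-chromene-6-carboxylate
Product: 21 (±)-methyl 5-{[4-(tert-butyldimethylsilyloxy)-5,8-dihydroxy-2,2-dimethylchroman-6-yl]oxy}-7-(methoxymethoxy)-2,2-dimethyl-8-(3-methylbut-2-en-1-yl)-2H-chromene-6-carboxylate, via aryloxyquinone 20 (not isolated)
Conditions: PhI(OAc)2, MeCN–H2O (4:1), 0 °C; then aq. Na2S2O4, EtOAc, rt
Reagents that add atoms: water, O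
Why: Oxidative demethylation of a para-methoxyphenol by the trivalent-iodine reagent (water adds at the methoxy carbon, methanol leaves) gives the quinone, which dithionite reduces in the same flask; ring A has no free hydroxyl and should be spared.

Step 14
Reactants: 21 (±)-methyl 5-{[4-(tert-butyldimethylsilyloxy)-5,8-dihydroxy-2,2-dimethylchroman-6-yl]oxy}-7-(methoxymethoxy)-2,2-dimethyl-8-(3-methylbut-2-en-1-yl)-2H-chromene-6-carboxylate
Product: 22 (±)-5-{[4-(tert-butyldimethylsilyloxy)-5,8-dihydroxy-2,2-dimethylchroman-6-yl]oxy}-7-(methoxymethoxy)-2,2-dimethyl-8-(3-methylbut-2-en-1-yl)-2H-chromene-6-carboxylic acid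
Conditions: LiI, pyridine, 110 °C, Ar; then aq. HCl to pH 4, 0 °C
Reagents that add atoms: none
Why: SN2 dealkylation of the methyl ester by iodide attacks the methyl carbon and is therefore indifferent to the two ortho substituents that shield the carbonyl; the electron-rich acid is freed cold and used directly to avoid decarboxylation.

Step 15
Reactants: 22 (±)-5-{[4-(tert-butyldimethylsilyloxy)-5,8-dihydroxy-2,2-dimethylchroman-6-yl]oxy}-7-(methoxymethoxy)-2,2-dimethyl-8-(3-methylbut-2-en-1-yl)-2H-chromene-6-carboxylic acid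
Product: 23 (±)-depsidone lactone: garcinisidone D skeleton with the ring A hydroxyl as MOM ether and ring B as 4-(tert-butyldimethylsilyloxy)-3,4-dihydropyran (seven-membered lactone between the ring A carboxyl and the chroman O5; chroman 8-OH free)
Conditions: EDC·HCl, DMAP, CH2Cl2 (2 mM), 0 °C → rt, Ar
Reagents that add atoms: none
Why: Carbodiimide (Steglich-type) lactonisation, the classical depsidone ring closure; only the hydroxyl ortho to the diaryl ether oxygen can reach the activated acid through a seven-membered ring, and high dilution holds back intermolecular acylation of the other.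

Step 16
Reactants: 23 (±)-depsidone lactone with MOM ether and 4-silyloxy group
Product: 25 garcinisidone D, via garcinisidone D methoxymethyl ether 24 (not isolated)
Conditions: p-TsOH·H2O (cat.), toluene, 60 °C; then MeOH, 3 M HCl, 45 °C
Reagents that add atoms: none
Why: Acid-catalysed E1 loss of the benzylic silyloxy group (cation stabilised by the ortho pyran oxygen) should give the 2H-chromene while the MOM ether still caps the hydroxyl next to the prenyl group; methanolic HCl then cleaves the MOM acetal, conditions that 2,2-dimethylchromenes and prenyl groups normally survive.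

**Compound list**
1 | 2,2-dimethyl-2,3-dihydro-4H-pyran-4-one | CC1(C)CC(=O)C=CO1 | starting material
2 | (±)-2,2-dimethyl-3,4-dihydro-2H-pyran-4-ol | CC1(C)CC(O)C=CO1 | intermediate
3 | (±)-tert-butyl[(2,2-dimethyl-3,4-dihydro-2H-pyran-4-yl)oxy]dimethylsilane | CC1(C)CC(O[Si](C)(C)C(C)(C)C)C=CO1 | intermediate
4 | chromium hexacarbonyl Cr(CO)6 | O=C=[Cr](=C=O)(=C=O)(=C=O)(=C=O)=C=O | starting material
5 | (±)-[4-(tert-butyldimethylsilyloxy)-2,2-dimethyl-3,4-dihydro-2H-pyran-6-yl]lithium | [Li]C1=CC(O[Si](C)(C)C(C)(C)C)CC(C)(C)O1 | intermediate (not isolated)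
6 | lithium pentacarbonyl{[4-(tert-butyldimethylsilyloxy)-2,2-dimethyl-3,4-dihydro-2H-pyran-6-yl]carbonyl}chromate, racemic | [Li+].[O-]C(C1=CC(O[Si](C)(C)C(C)(C)C)CC(C)(C)O1)=[Cr](=C=O)(=C=O)(=C=O)(=C=O)=C=O | intermediate (not isolated)
7 | (±)-pentacarbonyl{methoxy[4-(tert-butyldimethylsilyloxy)-2,2-dimethyl-3,4-dihydro-2H-pyran-6-yl]carbene}chromium | COC(C1=CC(O[Si](C)(C)C(C)(C)C)CC(C)(C)O1)=[Cr](=C=O)(=C=O)(=C=O)(=C=O)=C=O | intermediate
8 | methyl 2,4,6-trihydroxybenzoate | COC(=O)c1c(O)cc(O)cc1O | starting material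
9 | methyl 2,4,6-trihydroxy-3-(3-methylbut-2-en-1-yl)benzoate | COC(=O)c1c(O)cc(O)c(CC=C(C)C)c1O | intermediate
10 | methyl 2,6-dihydroxy-3-(3-methylbut-2-en-1-yl)-4-[(2-methylbut-3-yn-2-yl)oxy]benzoate | COC(=O)c1c(O)cc(OC(C)(C)C#C)c(CC=C(C)C)c1O | intermediate
11 | methyl 6-(tert-butyldimethylsilyloxy)-2-hydroxy-3-(3-methylbut-2-en-1-yl)-4-[(2-methylbut-3-yn-2-yl)oxy]benzoate | COC(=O)c1c(O[Si](C)(C)C(C)(C)C)cc(OC(C)(C)C#C)c(CC=C(C)C)c1O | intermediate
12 | methyl 6-(tert-butyldimethylsilyloxy)-2-(methoxymethoxy)-3-(3-methylbut-2-en-1-yl)-4-[(2-methylbut-3-yn-2-yl)oxy]benzoate | COC(=O)c1c(O[Si](C)(C)C(C)(C)C)cc(OC(C)(C)C#C)c(CC=C(C)C)c1OCOC | intermediate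
13 | methyl 5-(tert-butyldimethylsilyloxy)-7-(methoxymethoxy)-2,2-dimethyl-8-(3-methylbut-2-en-1-yl)-2H-chromene-6-carboxylate | COC(=O)c1c(O[Si](C)(C)C(C)(C)C)c2C=CC(C)(C)Oc2c(CC=C(C)C)c1OCOC | intermediate
14 | methyl 5-hydroxy-7-(methoxymethoxy)-2,2-dimethyl-8-(3-methylbut-2-en-1-yl)-2H-chromene-6-carboxylate | COC(=O)c1c(O)c2C=CC(C)(C)Oc2c(CC=C(C)C)c1OCOC | intermediate
15 | (bromoethynyl)triisopropylsilane | CC(C)[Si](C#CBr)(C(C)C)C(C)C | starting material
16 | methyl 7-(methoxymethoxy)-2,2-dimethyl-8-(3-methylbut-2-en-1-yl)-5-{[(triisopropylsilyl)ethynyl]oxy}-2H-chromene-6-carboxylate | COC(=O)c1c(OC#C[Si](C(C)C)(C(C)C)C(C)C)c2C=CC(C)(C)Oc2c(CC=C(C)C)c1OCOC | intermediate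
17 | methyl 5-(ethynyloxy)-7-(methoxymethoxy)-2,2-dimethyl-8-(3-methylbut-2-en-1-yl)-2H-chromene-6-carboxylate | C#COc1c(C(=O)OC)c(OCOC)c(CC=C(C)C)c2OC(C)(C)C=Cc12 | intermediate
18 | tricarbonylchromium η6-complex of phenol 19, racemic | COc1cc(Oc2c(C(=O)OC)c(OCOC)c(CC=C(C)C)c3OC(C)(C)C=Cc23)c(O)c2C(O[Si](C)(C)C(C)(C)C)CC(C)(C)Oc12.O=C=[Cr](=C=O)=C=O | intermediate (not isolated)
19 | (±)-methyl 5-{[4-(tert-butyldimethylsilyloxy)-5-hydroxy-8-methoxy-2,2-dimethylchroman-6-yl]oxy}-7-(methoxymethoxy)-2,2-dimethyl-8-(3-methylbut-2-en-1-yl)-2H-chromene-6-carboxylate | COc1cc(Oc2c(C(=O)OC)c(OCOC)c(CC=C(C)C)c3OC(C)(C)C=Cc23)c(O)c2C(O[Si](C)(C)C(C)(C)C)CC(C)(C)Oc12 | intermediate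
20 | (±)-methyl 5-{[4-(tert-butyldimethylsilyloxy)-2,2-dimethyl-5,8-dioxo-3,4,5,8-tetrahydro-2H-chromen-6-yl]oxy}-7-(methoxymethoxy)-2,2-dimethyl-8-(3-methylbut-2-en-1-yl)-2H-chromene-6-carboxylate | O=C1C=C(Oc2c(C(=O)OC)c(OCOC)c(CC=C(C)C)c3OC(C)(C)C=Cc23)C(=O)C2=C1OC(C)(C)CC2O[Si](C)(C)C(C)(C)C | intermediate (not isolated)
21 | (±)-methyl 5-{[4-(tert-butyldimethylsilyloxy)-5,8-dihydroxy-2,2-dimethylchroman-6-yl]oxy}-7-(methoxymethoxy)-2,2-dimethyl-8-(3-methylbut-2-en-1-yl)-2H-chromene-6-carboxylate | Oc1cc(Oc2c(C(=O)OC)c(OCOC)c(CC=C(C)C)c3OC(C)(C)C=Cc23)c(O)c2C(O[Si](C)(C)C(C)(C)C)CC(C)(C)Oc12 | intermediate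
22 | (±)-5-{[4-(tert-butyldimethylsilyloxy)-5,8-dihydroxy-2,2-dimethylchroman-6-yl]oxy}-7-(methoxymethoxy)-2,2-dimethyl-8-(3-methylbut-2-en-1-yl)-2H-chromene-6-carboxylic acid | Oc1cc(Oc2c(C(=O)O)c(OCOC)c(CC=C(C)C)c3OC(C)(C)C=Cc23)c(O)c2C(O[Si](C)(C)C(C)(C)C)CC(C)(C)Oc12 | intermediate
23 | (±)-depsidone lactone: garcinisidone D with the ring A hydroxyl as MOM ether and the ring B pyran as its 3,4-dihydro-4-(tert-butyldimethylsilyloxy) form | CC(C)=CCc1c(OCOC)c2c(c3c1OC(C)(C)C=C3)Oc1cc(O)c3c(c1OC2=O)C(O[Si](C)(C)C(C)(C)C)CC(C)(C)O3 | intermediate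
24 | garcinisidone D methoxymethyl ether (MOM on the ring A hydroxyl) | CC(C)=CCc1c(OCOC)c2c(c3c1OC(C)(C)C=C3)Oc1cc(O)c3c(c1OC2=O)C=CC(C)(C)O3 | intermediate (not isolated)
25 | garcinisidone D | CC(C)=CCc1c(O)c2c(c3c1OC(C)(C)C=C3)Oc1cc(O)c3c(c1OC2=O)C=CC(C)(C)O3 | target

**Step count**
Total: 16 steps. Longest linear sequence: 13 steps (8 to 25, steps 4–16).

**Steps most likely to fail**

1. Step 12 (benzannulation). The ynol ether may insert and stop at the oxygen-stabilised dienylcarbene, the carbene may cyclise without taking up CO or be trapped by the neighbouring chromene alkene, or the ynol ether may polymerise before it is consumed. Fallback: the aryl ether is no longer carried on the alkyne; the C6–O bond is made by addition–elimination on a bromoquinone. Carbene 7 and ethynyltrimethylsilane (THF, 55 °C, then air; silicon next to the hydroxyl, the usual orientation of a terminal alkyne) should give (±)-4-(tert-butyldimethylsilyloxy)-8-methoxy-2,2-dimethyl-6-(trimethylsilyl)chroman-5-ol F1. NBS (MeCN, 0 °C) replaces silicon by bromine ortho to the hydroxyl and gives (±)-6-bromo-4-(tert-butyldimethylsilyloxy)-8-methoxy-2,2-dimethylchroman-5-ol F2. PhI(OAc)2 in wet MeCN gives (±)-6-bromo-4-(tert-butyldimethylsilyloxy)-2,2-dimethylchroman-5,8-dione F3. Phenol 14 with K2CO3 in MeCN adds at C6 (activated by the C8 carbonyl) and bromide leaves. The fallback sets out from 7 and 14 and comes back at quinone 20, which is reduced to 21 as in step 13; steps 10 and 11 fall away.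

2. Step 10 (O-alkynylation). C–O bond formation may be slow at a phenol hindered on both flanks (ester and peri CH), while the bromoalkyne is lost to reductive homocoupling or to base-induced addition of phenoxide across the triple bond. Fallback: build the ynol ether by addition–elimination instead of cross-coupling. Phenol 14 with trichloroethylene and K2CO3 (DMF, 70 °C; addition to dichloroacetylene formed in the flask) should give methyl 5-{[(E)-1,2-dichlorovinyl]oxy}-7-(methoxymethoxy)-2,2-dimethyl-8-(3-methylbut-2-en-1-yl)-2H-chromene-6-carboxylate F4. n-BuLi (2.1 equiv, THF, −90 °C, inverse addition, methanol quench) eliminates HCl and exchanges the second chlorine; the ester, shielded by two ortho oxygen substituents, is the point to watch. The fallback sets out from 14 and comes back at 17; step 11 falls away.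

3. Step 16 (elimination and MOM cleavage). Ionisation of the benzylic silyl ether is slowed by the acyloxy group now ortho to it; stronger acid would then let the prenyl group cyclise onto the freed hydroxyl or let methanol open the lactone. Fallback: move the elimination to phenol 19, where the free ortho hydroxyl helps ionisation and the MOM group is untouched. 19 with catalytic p-TsOH·H2O (toluene, 40 °C) should give methyl 5-[(5-hydroxy-8-methoxy-2,2-dimethyl-2H-chromen-6-yl)oxy]-7-(methoxymethoxy)-2,2-dimethyl-8-(3-methylbut-2-en-1-yl)-2H-chromene-6-carboxylate F5. PhI(OAc)2 in wet MeCN gives the corresponding 2H-chromene-5,8-dione F6, reduced in the same flask by Na2S2O4 to the 5,8-dihydroxy-2H-chromene F7. LiI in pyridine gives the carboxylic acid F8, and EDC·HCl/DMAP at high dilution closes the lactone. The fallback sets out from 19 and comes back at 24, which is then isolated and needs only methanolic HCl to reach 25.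

**Further compounds**
F1 | step 12 | (±)-4-(tert-butyldimethylsilyloxy)-8-methoxy-2,2-dimethyl-6-(trimethylsilyl)chroman-5-ol | COc1cc([Si](C)(C)C)c(O)c2C(O[Si](C)(C)C(C)(C)C)CC(C)(C)Oc12
F2 | step 12 | (±)-6-bromo-4-(tert-butyldimethylsilyloxy)-8-methoxy-2,2-dimethylchroman-5-ol | COc1cc(Br)c(O)c2C(O[Si](C)(C)C(C)(C)C)CC(C)(C)Oc12
F3 | step 12 | (±)-6-bromo-4-(tert-butyldimethylsilyloxy)-2,2-dimethylchroman-5,8-dione | O=C1C=C(Br)C(=O)C2=C1OC(C)(C)CC2O[Si](C)(C)C(C)(C)C
F4 | step 10 | methyl 5-{[(E)-1,2-dichlorovinyl]oxy}-7-(methoxymethoxy)-2,2-dimethyl-8-(3-methylbut-2-en-1-yl)-2H-chromene-6-carboxylate | COC(=O)c1c(O/C(Cl)=C\Cl)c2C=CC(C)(C)Oc2c(CC=C(C)C)c1OCOC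
F5 | step 16 | methyl 5-[(5-hydroxy-8-methoxy-2,2-dimethyl-2H-chromen-6-yl)oxy]-7-(methoxymethoxy)-2,2-dimethyl-8-(3-methylbut-2-en-1-yl)-2H-chromene-6-carboxylate | COc1cc(Oc2c(C(=O)OC)c(OCOC)c(CC=C(C)C)c3OC(C)(C)C=Cc23)c(O)c2C=CC(C)(C)Oc12
F6 | step 16 | methyl 5-[(2,2-dimethyl-5,8-dioxo-5,8-dihydro-2H-chromen-6-yl)oxy]-7-(methoxymethoxy)-2,2-dimethyl-8-(3-methylbut-2-en-1-yl)-2H-chromene-6-carboxylate | O=C1C=C(Oc2c(C(=O)OC)c(OCOC)c(CC=C(C)C)c3OC(C)(C)C=Cc23)C(=O)C2=C1OC(C)(C)C=C2
F7 | step 16 | methyl 5-[(5,8-dihydroxy-2,2-dimethyl-2H-chromen-6-yl)oxy]-7-(methoxymethoxy)-2,2-dimethyl-8-(3-methylbut-2-en-1-yl)-2H-chromene-6-carboxylate | Oc1cc(Oc2c(C(=O)OC)c(OCOC)c(CC=C(C)C)c3OC(C)(C)C=Cc23)c(O)c2C=CC(C)(C)Oc12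
F8 | step 16 | 5-[(5,8-dihydroxy-2,2-dimethyl-2H-chromen-6-yl)oxy]-7-(methoxymethoxy)-2,2-dimethyl-8-(3-methylbut-2-en-1-yl)-2H-chromene-6-carboxylic acid | Oc1cc(Oc2c(C(=O)O)c(OCOC)c(CC=C(C)C)c3OC(C)(C)C=Cc23)c(O)c2C=CC(C)(C)Oc12
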